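I follow the amounts of J and Z in this flask as one number, their ratio (the cumulative selectivity), on a logarithmic scale.

all flasks: E 200 mM (held)
- eta: D 1 M; G 0.70 M; the very flask that is asked about, followed so far
- flask: D 1.0 M; G 0.700 M; time 8.0 h

eta run (percent of the D charged)

| time / h | J / % | Z / % |
|---|---|---|
| 0.333 | 2.4 | 6.9 |
| 0.500 | 5.7 | 7.4 |
| 0.667 | 7.8 | 9.4 |
| 1.00 | 12.2 | 13.0 |
| 1.50 | 19.0 | 15.7 |
| 2.50 | 29.5 | 19.3 |
| 4.00 | 38.9 | 20.9 |

(standard deviation of a reading: 0.5 percentage points)

- at the start none of E is in solution

- share of J in J plus Z at 3.0 min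
- share of J in J plus Z at 30 min
- share of J in J plus Z at 8.0 h
- which of J and Z there is more of at 8.0 h

In the readings of this flask the ratio of J to Z climbs from 0.348 at 0.333 h to 1.86 at 4.00 h. So between those readings its base-ten logarithm rises on average by 0.675 for each tenfold step in time; I call this reading the decade gain. Over the last two readings it is smaller, 0.419, so I carry it backward in time, not forward.

I start from the reading at 1.00 h, where J is 12.2% against 2.4% at the first reading, so the scatter of 0.5 percentage points counts for less there. Going back to 3.0 min gives my own ratio of 0.124, a J share of 11.0%.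

The forecast says 5% at 3.0 min, 40% at 30 min and 68% at 8.0 h, with J ahead at 8.0 h, and for the early time it reasons that “little E is in solution”. My early share is higher.

This flask gives a J share of 11.4% at 3.0 min, 40.9% at 30 min and 67.6% at 8.0 h, with J ahead at 8.0 h.

D → L (k = 1.30 × 10⁻⁴ s⁻¹); L → Q (k = 0.270 s⁻¹); X + L → J (k = 7.80 M⁻¹ s⁻¹); E ⇌ X, rate k4*(csat - [X]) (kL = 3.10 × 10⁻⁴ s⁻¹); G + L → Z (k = 0.430 M⁻¹ s⁻¹) J equals Z in this flask at 1.02 h. From that level point, the decade gain gives a ratio of 0.130 at 3.0 min, a share of 11.5%. In the neighbour charged with 1.8 M of G, the share at 3.0 min is 4.95%. A tenfold step at the same gain gives a ratio of 0.246 at 30 min, a share of 19.7%, and at 30 min that neighbour stands at 24.3%.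

Readings and results are calculated for an exercise, noise included.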